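**Retrosynthetic overview** (ring atoms numbered as in chroman-4-one)
1. Feature: the benzene ring C4a–C5–C6–C7–C8–C8a is hexasubstituted, with oxygens on C5, C7 and C8a that need three different fates. C8, its stereogenic CH, the CH2 and the ester carbon are C2–C5 of a 3-propylglutaric half-ester whose acid carbon is C8a.
2. Dihydropyranone last: O1–C2 by quinine-catalysed oxa-Michael closure (cis C2/C3), C4–C4a by O-tigloylation and Fries shift; then O5 (ethyl) and O7 (silyl) are unmasked.
3. Benzene ring: benzannulation of a 3-silyloxycyclobutenone with ethoxyacetylene makes C4a–C8a and C5–C6 and delivers O8a as free OH, O5 as OEt, O7 as OSi and C4a as CH.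
4. Cyclobutenone: [2+2] of the ketene from the (S)-half-ester acid chloride with an allyl silyl ynol ether; the half-ester comes from desymmetrising methanolysis of 3-propylglutaric anhydride.
5. Ring order: cyclobutenone (consumed) → benzene ring → dihydropyranone ring.

Key step: step 5

Assumption: the C6 side chain is carried as allyl through the two Lewis-acid steps and completed to prenyl by cross-metathesis, because a trisubstituted alkene would add the HCl that the Fries step releases.

**Route**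

Step 1
Reactants: 1 3-propylglutaric anhydride (4-propyloxane-2,6-dione)
Product: 2 (3S)-5-methoxy-5-oxo-3-propylpentanoic acid
Conditions: quinidine (1.1 equiv), MeOH (3 equiv), PhMe, −55 °C; aq. HCl wash (alkaloid recovered)
Reagents that add atoms: methanol, SMILES CO
Why: Alkaloid-mediated desymmetrising methanolysis of a prochiral cyclic anhydride, in which the quinuclidine nitrogen delivers methanol to one enantiotopic carbonyl, should set C3 as S (quinine gives the antipode; the sense is checked on 2 and the ee raised if needed by crystallising the 1-phenylethylammonium salt).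

Step 2
Reactants: 2 (3S)-5-methoxy-5-oxo-3-propylpentanoic acid
Product: 3 methyl (3R)-5-chloro-5-oxo-3-propylpentanoate
Conditions: (COCl)2, DMF (cat.), CH2Cl2, 0 °C → rt; concentrated and used crude
Reagents that add atoms: oxalyl chloride, SMILES O=C(Cl)C(=O)Cl
Why: Acid chloride formation under Vilsmeier-type catalysis is cold and neutral, so the half-ester does not equilibrate through the symmetric anhydride and the centre (β to the acyl group, R only by a change of CIP priorities) is kept.

Step 3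
Reactants: 4 pent-1-en-4-yne
Product: 7 triisopropyl(pent-4-en-1-yn-1-yloxy)silane, via pent-4-en-1-yn-1-yllithium 5 (not isolated), via lithium pent-4-en-1-yn-1-olate 6 (not isolated)
Conditions: LiN(SiMe3)2 (2.1 equiv), tBuOOH, THF, −78 → 0 °C; then iPr3SiOTf, −78 °C → rt
Reagents that add atoms: tert-butyl hydroperoxide, SMILES CC(C)(C)OO; triisopropylsilyl trifluoromethanesulfonate, SMILES CC(C)[Si](OS(=O)(=O)C(F)(F)F)(C(C)C)C(C)C
Why: Acetylide-to-ynolate oxidation by lithium tert-butyl peroxide followed by O-silylation with the bulky silyl triflate should give a stable silyl ynol ether, and LiN(SiMe3)2 is too weak a base to touch the doubly activated CH2.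

Step 4
Reactants: 3 methyl (3R)-5-chloro-5-oxo-3-propylpentanoate; 7 triisopropyl(pent-4-en-1-yn-1-yloxy)silane
Product: 9 methyl (3R)-3-[4-oxo-3-(prop-2-en-1-yl)-2-(triisopropylsilyloxy)cyclobut-2-en-1-yl]hexanoate (both ring epimers), via aldoketene 8 (not isolated)
Conditions: Et3N (1.5 equiv), CH2Cl2, rt, slow addition of 3 to 7 and base; filtration through Et3N-deactivated silica
Reagents that add atoms: none
Why: Dehydrochlorination gives the monoalkylketene, and ketene–ynol ether [2+2] cycloaddition with the nucleophilic allyl-bearing carbon of 7 bonding to the ketene carbonyl carbon should place C=O, allyl, OSi and the side chain around the ring in that order; the new ring CH forms as both epimers, which converge in step 5, and the side-chain centre is β to the ketene and untouched.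

Step 5
Reactants: 9 methyl (3R)-3-[4-oxo-3-(prop-2-en-1-yl)-2-(triisopropylsilyloxy)cyclobut-2-en-1-yl]hexanoate; 10 ethoxyacetylene
Product: 15 methyl (3R)-3-[4-ethoxy-2-hydroxy-5-(prop-2-en-1-yl)-6-(triisopropylsilyloxy)phenyl]hexanoate, via silyloxyvinylketene 11 (not isolated), via vinylcyclobutenone 12 (not isolated), via dienylketene 13 (not isolated), via cyclohexadienone 14 (not isolated)
Conditions: 10 (3 equiv, hexanes solution), PhMe, sealed tube, 80 °C then 110 °C; crude phenol acylated the same day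
Reagents that add atoms: none
Why: Conrotatory 4π opening of 9 (C8–C8a cleaved) gives vinylketene 11; the nucleophilic CH terminus of ethoxyacetylene bonds to the ketene carbonyl carbon (C4a–C8a) and the ethoxy-bearing carbon to the ketene α-carbon (C5–C6) in a [2+2] cycloaddition to 12, which opens to dienylketene 13. The benzene ring, the only ring closed, is formed by thermal disrotatory 6π electrocyclisation of 13 (C8–C8a re-formed) to dienone 14, which tautomerises to phenol 15. The closest known reaction type is the cyclobutenone–alkoxyalkyne benzannulation (Danheiser benzannulation); the 2,4-dialkyl-3-silyloxy pattern leading to a fully substituted ring has not been demonstrated and is the main risk of the route. No stereocentre is created: the ring CH of 9 becomes sp2, and the side-chain centre lies outside the reacting π system, is not α to a carbonyl and should be retained. The step needs the regiochemistry of the [2+2] addition, which the polarity of ketene and ynol ether secures, and the Z geometry of 13, which is reached because unproductive ring openings are reversible. The phenol sits next to the ester-bearing chain and could lactonise to a dihydrocoumarin, so it is not stored.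

Step 6
Reactants: 15 methyl (3R)-3-[4-ethoxy-2-hydroxy-5-(prop-2-en-1-yl)-6-(triisopropylsilyloxy)phenyl]hexanoate; 16 tigloyl chloride [(2E)-2-methylbut-2-enoyl chloride]
Product: 17 5-ethoxy-2-[(3R)-1-methoxy-1-oxohexan-3-yl]-4-(prop-2-en-1-yl)-3-(triisopropylsilyloxy)phenyl (2E)-2-methylbut-2-enoate
Conditions: pyridine, DMAP (cat.), CH2Cl2, 0 °C → rt
Reagents that add atoms: none
Why: DMAP-catalysed O-acylation of the phenol is fast and removes the risk of lactonisation, and pyridine in place of a trialkylamine avoids vinylketene formation and deconjugation of the tigloyl group.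

Step 7
Reactants: 17 5-ethoxy-2-[(3R)-1-methoxy-1-oxohexan-3-yl]-4-(prop-2-en-1-yl)-3-(triisopropylsilyloxy)phenyl (2E)-2-methylbut-2-enoate
Product: 19 methyl (3R)-3-[4-ethoxy-2-hydroxy-3-[(2E)-2-methylbut-2-enoyl]-5-(prop-2-en-1-yl)-6-(triisopropylsilyloxy)phenyl]hexanoate, via trichlorotitanium phenoxide 18 (not isolated)
Conditions: TiCl4 (2 equiv), 2,6-di-tert-butyl-4-methylpyridine (1.2 equiv), CH2Cl2, −40 → 0 °C; cold aq. NaHCO3
Reagents that add atoms: none
Why: Lewis-acid Fries rearrangement returns the tigloyl cation to C4a, the only unsubstituted ring carbon and the one activated by O5, O7 and O8a, giving the chelated ortho-hydroxy ketone with the E-enone intact; the hindered pyridine traps the HCl released, and the alkene is kept monosubstituted at this stage so that it does not add HCl.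

Step 8
Reactants: 19 methyl (3R)-3-[4-ethoxy-2-hydroxy-3-[(2E)-2-methylbut-2-enoyl]-5-(prop-2-en-1-yl)-6-(triisopropylsilyloxy)phenyl]hexanoate
Product: 21 methyl (3R)-3-[(2R,3S)-5-ethoxy-2,3-dimethyl-4-oxo-6-(prop-2-en-1-yl)-7-(triisopropylsilyloxy)-3,4-dihydro-2H-chromen-8-yl]hexanoate, via chromanone enol 20 (not isolated)
Conditions: (−)-quinine (20 mol %), PhCl, 15 °C
Reagents that add atoms: none
Why: Cinchona-alkaloid-catalysed intramolecular oxa-Michael addition (6-endo-trig), in which quinine as a bifunctional base delivers the C8a phenoxide to one face of the E-enone so that C2 should be set R, and the enol 20 is then protonated at C3 from the face away from the C2 methyl under kinetic control, giving the cis (2R,3S) ring; only O8a can add because O5 is an ethyl ether.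

Step 9
Reactants: 21 methyl (3R)-3-[(2R,3S)-5-ethoxy-2,3-dimethyl-4-oxo-6-(prop-2-en-1-yl)-7-(triisopropylsilyloxy)-3,4-dihydro-2H-chromen-8-yl]hexanoate
Product: 23 methyl (3R)-3-[(2R,3S)-5-hydroxy-2,3-dimethyl-4-oxo-6-(prop-2-en-1-yl)-7-(triisopropylsilyloxy)-3,4-dihydro-2H-chromen-8-yl]hexanoate, via dichloroboryl chelate 22 (not isolated)
Conditions: BCl3 (1 M in CH2Cl2, 1.5 equiv), CH2Cl2, −78 → −20 °C; pH 7 buffer at −20 °C
Reagents that add atoms: none
Why: Chelation-directed ether cleavage, in which BCl3 binds the C4 carbonyl and O5 so that chloride removes only the peri ethyl group; at low temperature and without base the cis C2/C3 centres, the methyl ester, the aryl silyl ether and the terminal alkene should be left alone.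

Step 10
Reactants: 23 methyl (3R)-3-[(2R,3S)-5-hydroxy-2,3-dimethyl-4-oxo-6-(prop-2-en-1-yl)-7-(triisopropylsilyloxy)-3,4-dihydro-2H-chromen-8-yl]hexanoate; 24 2-methylbut-2-ene
Product: 25 methyl (3R)-3-[(2R,3S)-5-hydroxy-2,3-dimethyl-6-(3-methylbut-2-en-1-yl)-4-oxo-7-(triisopropylsilyloxy)-3,4-dihydro-2H-chromen-8-yl]hexanoate
Conditions: second-generation Grubbs catalyst, (H2IMes)(PCy3)Cl2Ru=CHPh (5 mol %), 2-methylbut-2-ene/CH2Cl2 (1:2), 40 °C, sealed tube
Reagents that add atoms: none
Why: Olefin cross-metathesis of a terminal allylarene with excess 2-methylbut-2-ene is the standard allyl-to-prenyl conversion (propene is lost and the trisubstituted product does not re-enter), and the neutral ruthenium carbene leaves the chelated phenol, the ester and the epimerisable C3 centre alone.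

Step 11
Reactants: 25 methyl (3R)-3-[(2R,3S)-5-hydroxy-2,3-dimethyl-6-(3-methylbut-2-en-1-yl)-4-oxo-7-(triisopropylsilyloxy)-3,4-dihydro-2H-chromen-8-yl]hexanoate
Product: 26 methyl (3R)-3-[(2R,3S)-5,7-dihydroxy-2,3-dimethyl-6-(3-methylbut-2-en-1-yl)-4-oxo-3,4-dihydro-2H-chromen-8-yl]hexanoate (CNP0068017.1)
Conditions: Bu4NF/AcOH (1:1, 1.5 equiv), THF, 0 °C → rt
Reagents that add atoms: none
Why: Fluoride cleavage of the aryl silyl ether, buffered with acetic acid so that no free phenoxide or basic fluoride is present, should not epimerise C3, open the pyranone by retro-Michael reaction or let the new C7 phenol lactonise onto the ester.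

**Compound list**

1 | 3-propylglutaric anhydride (4-propyloxane-2,6-dione) | CCCC1CC(=O)OC(=O)C1 | starting material
2 | (3S)-5-methoxy-5-oxo-3-propylpentanoic acid | CCC[C@H](CC(=O)OC)CC(=O)O | intermediate
3 | methyl (3R)-5-chloro-5-oxo-3-propylpentanoate | CCC[C@H](CC(=O)OC)CC(=O)Cl | intermediate
4 | pent-1-en-4-yne | C=CCC#C | starting material
5 | pent-4-en-1-yn-1-yllithium | [Li]C#CCC=C | intermediate
6 | lithium pent-4-en-1-yn-1-olate | [Li+].[O-]C#CCC=C | intermediate
7 | triisopropyl(pent-4-en-1-yn-1-yloxy)silane | C=CCC#CO[Si](C(C)C)(C(C)C)C(C)C | intermediate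
8 | methyl (3R)-5-oxo-3-propylpent-4-enoate (aldoketene) | CCC[C@H](CC(=O)OC)C=C=O | intermediate
9 | methyl (3R)-3-[4-oxo-3-(prop-2-en-1-yl)-2-(triisopropylsilyloxy)cyclobut-2-en-1-yl]hexanoate, both ring epimers | CCC[C@H](CC(=O)OC)C1C(=O)C(CC=C)=C1O[Si](C(C)C)(C(C)C)C(C)C | intermediate
10 | ethoxyacetylene (ethoxyethyne) | CCOC#C | starting material
11 | methyl (3R)-3-[4-oxo-3-(prop-2-en-1-yl)-2-(triisopropylsilyloxy)buta-1,3-dien-1-yl]hexanoate (silyloxyvinylketene, either alkene geometry) | CCC[C@H](CC(=O)OC)C=C(O[Si](C(C)C)(C(C)C)C(C)C)C(CC=C)=C=O | intermediate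
12 | methyl (3R)-3-{2-[2-ethoxy-4-oxo-1-(prop-2-en-1-yl)cyclobut-2-en-1-yl]-2-(triisopropylsilyloxy)ethenyl}hexanoate (vinylcyclobutenone, both ring epimers) | CCC[C@H](CC(=O)OC)C=C(O[Si](C(C)C)(C(C)C)C(C)C)C1(CC=C)C(=O)C=C1OCC | intermediate
13 | methyl (3R)-3-[4-ethoxy-6-oxo-3-(prop-2-en-1-yl)-2-(triisopropylsilyloxy)hexa-1,3,5-trien-1-yl]hexanoate (dienylketene, central alkene Z in the productive isomer) | CCC[C@H](CC(=O)OC)C=C(O[Si](C(C)C)(C(C)C)C(C)C)C(CC=C)=C(OCC)C=C=O | intermediate
14 | methyl (3R)-3-[4-ethoxy-6-oxo-3-(prop-2-en-1-yl)-2-(triisopropylsilyloxy)cyclohexa-2,4-dien-1-yl]hexanoate, both ring epimers | CCC[C@H](CC(=O)OC)C1C(=O)C=C(OCC)C(CC=C)=C1O[Si](C(C)C)(C(C)C)C(C)C | intermediate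
15 | methyl (3R)-3-[4-ethoxy-2-hydroxy-5-(prop-2-en-1-yl)-6-(triisopropylsilyloxy)phenyl]hexanoate | CCC[C@H](CC(=O)OC)c1c(O)cc(OCC)c(CC=C)c1O[Si](C(C)C)(C(C)C)C(C)C | intermediate
16 | tigloyl chloride [(2E)-2-methylbut-2-enoyl chloride] | C/C=C(\C)C(=O)Cl | starting material
17 | 5-ethoxy-2-[(3R)-1-methoxy-1-oxohexan-3-yl]-4-(prop-2-en-1-yl)-3-(triisopropylsilyloxy)phenyl (2E)-2-methylbut-2-enoate | CCC[C@H](CC(=O)OC)c1c(OC(=O)/C(C)=C/C)cc(OCC)c(CC=C)c1O[Si](C(C)C)(C(C)C)C(C)C | intermediate
18 | trichlorotitanium phenoxide of 19 (chelated by the ketone) | CCC[C@H](CC(=O)OC)c1c(O[Ti](Cl)(Cl)Cl)c(C(=O)/C(C)=C/C)c(OCC)c(CC=C)c1O[Si](C(C)C)(C(C)C)C(C)C | intermediate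
19 | methyl (3R)-3-[4-ethoxy-2-hydroxy-3-[(2E)-2-methylbut-2-enoyl]-5-(prop-2-en-1-yl)-6-(triisopropylsilyloxy)phenyl]hexanoate | CCC[C@H](CC(=O)OC)c1c(O)c(C(=O)/C(C)=C/C)c(OCC)c(CC=C)c1O[Si](C(C)C)(C(C)C)C(C)C | intermediate
20 | methyl (3R)-3-[(2R)-5-ethoxy-4-hydroxy-2,3-dimethyl-6-(prop-2-en-1-yl)-7-(triisopropylsilyloxy)-2H-chromen-8-yl]hexanoate (enol of 21) | CCC[C@H](CC(=O)OC)c1c(O[Si](C(C)C)(C(C)C)C(C)C)c(CC=C)c(OCC)c2c1O[C@H](C)C(C)=C2O | intermediate
21 | methyl (3R)-3-[(2R,3S)-5-ethoxy-2,3-dimethyl-4-oxo-6-(prop-2-en-1-yl)-7-(triisopropylsilyloxy)-3,4-dihydro-2H-chromen-8-yl]hexanoate | CCC[C@H](CC(=O)OC)c1c(O[Si](C(C)C)(C(C)C)C(C)C)c(CC=C)c(OCC)c2c1O[C@H](C)[C@H](C)C2=O | intermediate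
22 | O5-dichloroboryl ether of 23 (chelated by the C4 carbonyl) | CCC[C@H](CC(=O)OC)c1c(O[Si](C(C)C)(C(C)C)C(C)C)c(CC=C)c(OB(Cl)Cl)c2c1O[C@H](C)[C@H](C)C2=O | intermediate
23 | methyl (3R)-3-[(2R,3S)-5-hydroxy-2,3-dimethyl-4-oxo-6-(prop-2-en-1-yl)-7-(triisopropylsilyloxy)-3,4-dihydro-2H-chromen-8-yl]hexanoate | CCC[C@H](CC(=O)OC)c1c(O[Si](C(C)C)(C(C)C)C(C)C)c(CC=C)c(O)c2c1O[C@H](C)[C@H](C)C2=O | intermediate
24 | 2-methylbut-2-ene | CC=C(C)C | starting material
25 | methyl (3R)-3-[(2R,3S)-5-hydroxy-2,3-dimethyl-6-(3-methylbut-2-en-1-yl)-4-oxo-7-(triisopropylsilyloxy)-3,4-dihydro-2H-chromen-8-yl]hexanoate | CCC[C@H](CC(=O)OC)c1c(O[Si](C(C)C)(C(C)C)C(C)C)c(CC=C(C)C)c(O)c2c1O[C@H](C)[C@H](C)C2=O | intermediate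
26 | methyl (3R)-3-[(2R,3S)-5,7-dihydroxy-2,3-dimethyl-6-(3-methylbut-2-en-1-yl)-4-oxo-3,4-dihydro-2H-chromen-8-yl]hexanoate (CNP0068017.1) | CCC[C@H](CC(=O)OC)c1c(O)c(CC=C(C)C)c(O)c2c1O[C@H](C)[C@H](C)C2=O | target

**Step count and risks**

Total steps: 11. Longest linear sequence: 10 steps (1 → 2 → 3 → 9 → 15 → 17 → 19 → 21 → 23 → 25 → 26); step 3 is the side branch.

The three steps most likely to fail, in order:

Step 5. The push–pull cyclobutenone may open only at temperatures where ethoxyacetylene fragments to ketene and ethene. The crowded vinylketene may dimerise or acylate the product phenol faster than it adds the alkyne, and the phenol may lactonise during heating. The fallback gives up the cyclobutenone and decorates a preformed ring, so it does not branch from a numbered compound: it replaces steps 1 to 5, sets out from commercial 5,7-dihydroxy-4-propyl-2H-chromen-2-one F1 and comes back at 15. O7 is ethylated selectively (EtI, 1 equiv, K2CO3, acetone) to 7-ethoxy-5-hydroxy-4-propyl-2H-chromen-2-one F2. O5 is allylated (allyl bromide, K2CO3, DMF) to 7-ethoxy-5-(prop-2-en-1-yloxy)-4-propyl-2H-chromen-2-one F3. An aromatic Claisen rearrangement (N,N-diethylaniline, 190 °C) moves the allyl group to C6, the only free ortho position, giving 7-ethoxy-5-hydroxy-6-(prop-2-en-1-yl)-4-propyl-2H-chromen-2-one F4. Silylation (iPr3SiOTf, 2,6-lutidine) gives 7-ethoxy-6-(prop-2-en-1-yl)-4-propyl-5-(triisopropylsilyloxy)-2H-chromen-2-one F5. Copper hydride asymmetric conjugate reduction (Cu(OAc)2, the enantiomer of DTBM-SEGPHOS that gives 4R, polymethylhydrosiloxane, tBuOH, PhMe) sets the side-chain centre in (4R)-7-ethoxy-6-(prop-2-en-1-yl)-4-propyl-5-(triisopropylsilyloxy)-3,4-dihydro-2H-chromen-2-one F6. Acid-catalysed methanolysis (TsOH cat., MeOH) opens the lactone to 15, which is acylated at once as in step 6.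

Step 7. The Lewis acid may strip the silyl or ethyl ether, HCl may add to the allyl group, or the enone may close prematurely to racemic chromanone. The fallback sets out from 15 and comes back at 19, building the acyl group in two C–C bond formations without an acylium ion. Vilsmeier–Haack formylation (POCl3, DMF, 0 °C → rt; aq. NaOAc) at C4a gives methyl (3R)-3-[4-ethoxy-3-formyl-2-hydroxy-5-(prop-2-en-1-yl)-6-(triisopropylsilyloxy)phenyl]hexanoate F7. Addition of (E)-but-2-en-2-yllithium (from (E)-2-bromobut-2-ene and tBuLi, 2.2 equiv, THF, −78 °C) gives methyl (3R)-3-[4-ethoxy-2-hydroxy-3-[(2E)-1-hydroxy-2-methylbut-2-en-1-yl]-5-(prop-2-en-1-yl)-6-(triisopropylsilyloxy)phenyl]hexanoate F8 as both carbinol epimers. Oxidation with MnO2 (CH2Cl2, rt) gives 19 with the E geometry fixed by the alkenyl bromide.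

Step 8. Facial selectivity at C2 may be poor because the catalyst meets a hexasubstituted ring and a resident stereocentre next to the phenol, and the kinetic cis protonation may erode. The fallback sets out from 19 and comes back at 21, replacing catalyst control by separation. Cyclisation with an achiral amine (quinuclidine, PhCl, 15 °C) under the same kinetic conditions gives 21 together with methyl (3R)-3-[(2S,3R)-5-ethoxy-2,3-dimethyl-4-oxo-6-(prop-2-en-1-yl)-7-(triisopropylsilyloxy)-3,4-dihydro-2H-chromen-8-yl]hexanoate F9. The two are diastereomers because of the side-chain centre and are separated by preparative HPLC. F9 can be returned to 19 by E1cB ring opening of its lithium enolate (LiN(SiMe3)2, THF, −78 → 0 °C) and cyclised again.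

**Further compounds**

F1 | step 5 | 5,7-dihydroxy-4-propyl-2H-chromen-2-one | CCCC1=CC(=O)Oc2cc(O)cc(O)c21
F2 | step 5 | 7-ethoxy-5-hydroxy-4-propyl-2H-chromen-2-one | CCCC1=CC(=O)Oc2cc(OCC)cc(O)c21
F3 | step 5 | 7-ethoxy-5-(prop-2-en-1-yloxy)-4-propyl-2H-chromen-2-one | CCCC1=CC(=O)Oc2cc(OCC)cc(OCC=C)c21
F4 | step 5 | 7-ethoxy-5-hydroxy-6-(prop-2-en-1-yl)-4-propyl-2H-chromen-2-one | CCCC1=CC(=O)Oc2cc(OCC)c(CC=C)c(O)c21
F5 | step 5 | 7-ethoxy-6-(prop-2-en-1-yl)-4-propyl-5-(triisopropylsilyloxy)-2H-chromen-2-one | CCCC1=CC(=O)Oc2cc(OCC)c(CC=C)c(O[Si](C(C)C)(C(C)C)C(C)C)c21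
F6 | step 5 | (4R)-7-ethoxy-6-(prop-2-en-1-yl)-4-propyl-5-(triisopropylsilyloxy)-3,4-dihydro-2H-chromen-2-one | CCC[C@@H]1CC(=O)Oc2cc(OCC)c(CC=C)c(O[Si](C(C)C)(C(C)C)C(C)C)c21
F7 | step 7 | methyl (3R)-3-[4-ethoxy-3-formyl-2-hydroxy-5-(prop-2-en-1-yl)-6-(triisopropylsilyloxy)phenyl]hexanoate | CCC[C@H](CC(=O)OC)c1c(O)c(C=O)c(OCC)c(CC=C)c1O[Si](C(C)C)(C(C)C)C(C)C
F8 | step 7 | methyl (3R)-3-[4-ethoxy-2-hydroxy-3-[(2E)-1-hydroxy-2-methylbut-2-en-1-yl]-5-(prop-2-en-1-yl)-6-(triisopropylsilyloxy)phenyl]hexanoate, both carbinol epimers | CCC[C@H](CC(=O)OC)c1c(O)c(C(O)/C(C)=C/C)c(OCC)c(CC=C)c1O[Si](C(C)C)(C(C)C)C(C)C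
F9 | step 8 | methyl (3R)-3-[(2S,3R)-5-ethoxy-2,3-dimethyl-4-oxo-6-(prop-2-en-1-yl)-7-(triisopropylsilyloxy)-3,4-dihydro-2H-chromen-8-yl]hexanoate | CCC[C@H](CC(=O)OC)c1c(O[Si](C(C)C)(C(C)C)C(C)C)c(CC=C)c(OCC)c2c1O[C@@H](C)[C@@H](C)C2=O
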